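## The problem

The target is a 19-membered ansa lactam. A C1–C15 chain bridges the meta positions C16 and C20 of a 2-aminohydroquinone (arene C16–C21, nitrogen on C20, oxygens on C18 and C21) and is closed through the C1 anilide. Seven stereocentres lie in three clusters: C6/C7 (syn methoxy and carbamoyloxy), C10/C11/C12 (a methyl group followed by an erythro diol) and C14/C15 (syn methyl and methoxy). The E-C8=C9 alkene and the C13 methylene separate the clusters, so control between them is weak: C10 can steer C11 by 1,2-induction, but C14 can do little for C12. The C6/C7 and C14/C15 pairs therefore need reagent control, and the diol needs a reagent or the ring. The sensitive groups are the (2E,4Z)-dienamide (Z to E isomerisation), the primary carbamate on the allylic C7 (strong base, hydride), the benzylic C15 methyl ether on an electron-rich ring (acid, hydrogenolysis) and the free hydroquinone, which air oxidises to the quinone and which must be uncovered last. The C11–C12 diol is free, both carbinols are secondary, and they are flanked by the C10 methine and the C13 methylene. This is the retron of a reductive coupling of a C11 aldehyde with a C12 aldehyde, each of which can come from a primary alcohol. Such a closure must deliver the 10,11-syn relation and an erythro diol, which is cis on the ring.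

## Retrosynthesis

**32 to 31.** The two aryl O–Si bonds are cut last. Macrocycle 31 differs from target 32 only by a triisopropylsilyl ether on O18 and a tert-butyldimethylsilyl ether on O21. Silyl is preferred to methyl or methoxymethyl because buffered fluoride is tolerated by the free diol, the carbamate and the dienamide and leaves the hydroquinone reduced. Oxidative demethylation with (NH4)2Ce(NO3)6 would also attack the glycol.

**31 to 30.** C11–C12 is cut reductively to seco-dialdehyde 30. Compared with cuts at the amide bond, at C2=C3 or at C4–C5, this one removes a ring, a skeletal bond and two stereocentres at once. It leaves the diol unprotected and allows the carbamate to be in place, since no hydroxyl has to be distinguished afterwards. Dialdehyde 30 is acyclic with five stereocentres. The forward reaction must reduce only the aldehydes, close the 19-membered ring in preference to oligomers, and give the 10,11-syn, 11,12-erythro isomer. The first relation is asked of C10 (Felkin sense), the second of the samarium diolate and the ring. Two weak points of the precursor are reinforced. The C11 aldehyde has an α-centre that is also allylic, so 30 is made by buffered, non-basic oxidation and used at once. The exposed O18 carries the bulkier triisopropylsilyl group.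

**30 to 28.** Both aldehydes are traced to primary alcohols (29) and these to primary silyl ethers (28), so one acid treatment and one oxidation serve both ends. Alkyl silyl ethers must be cleaved beside aryl silyl ethers, which acid-catalysed methanolysis does.

**28 to 16 and 27.** The anilide N–C1 bond is cut to acid 16 (C1–C11) and aniline 27 (C12–C21), two halves of similar size. The carbamate is already on 16 because no later step could place it selectively. The forward reaction is the acylation of a hindered aniline without loss of the 4Z geometry.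

**16 to 10 and 11.** C2=C3 is cut by a Wittig disconnection that ends in lactol 10, not in a free Z-enal. Ylide 11 supplies C1, C2 and the C2 methyl group. O7 is unmasked in the same step (13) and takes the carbamate (15) before the ester is hydrolysed (16).

**10 to 7.** C4=C5 is cut by ring-closing metathesis of acrylate 8, made from alcohol 7. The six-membered ring of lactone 9 guarantees the Z geometry, and C3 and C4 come from the acrylate unit. This replaces the usual sequence of Z-selective phosphonate olefination, reduction and reoxidation, and needs no protecting group on O7.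

**7 to 1.** C6–C7 is cut by a (Z)-γ-methoxyallylboration of enal 5, which sets both centres syn under reagent control. Enal 5 comes from aldehyde 3 and ylide 4 (E-C8=C9), and 3 from hydroxy ester 1 through 2. The ester carbon of 1 becomes C9 and its hydroxymethyl carbon becomes C11, so the 10S centre requires the (R)-enantiomer of the hydroxy ester.

**27 to 17.** In aniline 27 the silyl groups on O21 and O12 are cut together (26). The amine and the phenol are traced to a nitro group and a benzyl ether, removed in one hydrogenation (25). The C12 hydroxyl is traced to a terminal alkene (23), the methyl ether to alcohol 22, and C14–C15 to a (Z)-crotylboration of aldehyde 20. Aldehyde 20 comes from 2,5-dihydroxybenzaldehyde 17 by silylation of the hydroxyl that is not hydrogen-bonded (18), nitration ortho to the remaining phenol (19) and benzylation. Benzyl, not silyl, sits on O21 while the nitro group is present, because a silyl ether of an o-nitrophenol next to the C15 alkoxide would be prone to migration or loss.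

## Roads not taken

**Alternative 1:** The cut runs through the arene. The C17–C18 bond and the benzene ring would be made last from cyclobutenone A1. Thermal ring opening to a dienylketene and 6π-electrocyclisation would give aminohydroquinone A2 with both phenols free and the nitrogen in place.
- Merits: the regiochemistry is written into A1, and there is no nitration and no phenol protection.
- Weak points: the bond from the cyclobutenone carbon to C16 of A1 must be made by a carbanion at C16, β to the C15 methoxy group, which is prone to elimination. All seven stereocentres, built linearly and protected with five silyl groups, must pass through that addition and a thermolysis. A2 is an air-sensitive aminohydroquinone that still has to be N-deallylated, acylated and cyclised, so the ring problem is only postponed.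
- Comparison: this road is better in avoiding the protection, nitration and hydrogenation sequence of steps 11–18. The chosen plan sets against it an arene fragment made from a commercial aldehyde by common reactions, full convergence, and a hydroquinone that stays masked until step 23.

**Alternative 2:** The cut is C2=C3. In A3 an anilide-stabilised phosphorus ylide at C2 would react with the open hydroxy-enal form of a C3 lactol. This would give macrolactam A4, with E-C2=C3 formed, the 19-membered ring closed and O7 set free.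
- Merits: Wittig macrocyclisation is a known reaction type and creates no stereocentre. The lactol secures the 4Z geometry (the same device is used intermolecularly in step 8). O7 emerges as the only free hydroxyl, ready for the carbamate.
- Weak points: the C11/C12 diol must be built and protected before closure, which costs a separate stereocontrolled C–C bond formation and two silyl groups. A weakly reactive ylide and a mostly closed lactol must meet at high dilution. The free O7 can add back to the new dienamide. Removal of two methoxymethyl ethers at the end needs acid beside the allylic carbamate.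
- Comparison: at ring closure this is the safer road, since nothing in it goes beyond known chemistry. The chosen plan sets against it that one step gives the ring, the C11–C12 bond and both carbinol centres, that the diol is never protected, and that the route is several steps shorter.

**Alternative 3:** The cut is C4–C5 at the alkyne level. Seco-diyne A5 would undergo ring-closing alkyne metathesis with a molybdenum alkylidyne such as [Mo(≡CC6H4OMe-4)(OSiPh3)3] to give enyne macrolactam A6 with loss of 2-butyne. Z-selective semireduction would follow.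
- Merits: alkyne metathesis is dependable at this ring size and tolerates ethers and silyl ethers. The Z-alkene comes from the alkyne, so closure has no geometry problem.
- Weak points: the anilide N–H and the propargylic C6 methoxy group sit next to the reacting alkynes. The semireduction must stop at the Z-diene of a conjugated enyne amide with two other alkenes present. A6 carries silyl ethers of two kinds on five oxygens, so O7 must be freed alone, carbamoylated, and the rest removed afterwards, with the diol again built and protected beforehand.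
- Comparison: for closing the ring this is probably the most reliable of the four roads. The chosen plan is shorter, leaves the diol unprotected and forms two stereocentres at closure, at the price of an unproven step.

Key step: step 22

Remark: atom numbers follow the ansamycin convention (C1 amide carbonyl, C15 benzylic carbon, arene C16–C21 with nitrogen on C20 and oxygens on C18 and C21).
Assumption: (+)-Ipc2BOMe denotes the reagent made from (−)-α-pinene. It is specified by its origin because the facial sense of both allylborations depends on it.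

## Route

Step 1
Reactants: 1 methyl (2R)-3-hydroxy-2-methylpropanoate
Product: 2 methyl (2R)-3-[(tert-butyldimethylsilyl)oxy]-2-methylpropanoate
Conditions: TBSCl, imidazole, CH2Cl2, 0 °C to rt
Reagents that add atoms: tert-butyldimethylsilyl chloride, CC(C)(C)[Si](C)(C)Cl
Why: Silylation of a primary alcohol; the TBS ether on O11 is stable to every step up to the acid methanolysis of step 20.

Step 2
Reactants: 2 methyl (2R)-3-[(tert-butyldimethylsilyl)oxy]-2-methylpropanoate
Product: 3 (2R)-3-[(tert-butyldimethylsilyl)oxy]-2-methylpropanal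
Conditions: i-Bu2AlH (1.05 equiv), CH2Cl2, −78 °C; aq. potassium sodium tartrate
Reagents that add atoms: none
Why: Partial reduction of an ester through the aluminium hemiacetal, which is stable at −78 °C; the aldehyde is used crude so that the α-centre is not put at risk.

Step 3
Reactants: 3 (2R)-3-[(tert-butyldimethylsilyl)oxy]-2-methylpropanal; 4 2-(triphenyl-λ5-phosphanylidene)propanal
Product: 5 (2E,4S)-5-[(tert-butyldimethylsilyl)oxy]-2,4-dimethylpent-2-enal
Conditions: toluene, 80 °C
Reagents that add atoms: none
Why: Wittig olefination with a formyl-stabilised ylide gives the E trisubstituted enal (C8=C9); the ylide is too weakly basic to epimerise the α-centre and reacts with the enal product far more slowly than with 3.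

Step 4
Reactants: 5 (2E,4S)-5-[(tert-butyldimethylsilyl)oxy]-2,4-dimethylpent-2-enal
Product: 7 (3S,4S,5E,7S)-8-[(tert-butyldimethylsilyl)oxy]-3-methoxy-5,7-dimethylocta-1,5-dien-4-ol, via diisopinocampheylborinate ester 6 (not isolated)
Conditions: allyl methyl ether, s-BuLi, THF, −78 °C; (+)-Ipc2BOMe; BF3·OEt2; 5, −78 °C; then NaOH, H2O2, 0 °C to rt
Reagents that add atoms: allyl methyl ether, COCC=C
Why: Brown (Z)-γ-methoxyallylboration; the Z reagent reacts through a chair transition state to give the syn methoxy alcohol, and the isopinocampheyl groups of this antipode direct attack to the Re face of the aldehyde, which sets 6S and 7S independently of the remote C10 centre.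

Step 5
Reactants: 7 (3S,4S,5E,7S)-8-[(tert-butyldimethylsilyl)oxy]-3-methoxy-5,7-dimethylocta-1,5-dien-4-ol
Product: 8 (3S,4S,5E,7S)-8-[(tert-butyldimethylsilyl)oxy]-3-methoxy-5,7-dimethylocta-1,5-dien-4-yl prop-2-enoate
Conditions: acryloyl chloride, i-Pr2NEt, DMAP (cat.), CH2Cl2, −20 to 0 °C
Reagents that add atoms: acryloyl chloride, C=CC(=O)Cl
Why: O-acylation of the secondary allylic alcohol; the acrylate supplies C3 and C4.

Step 6
Reactants: 8 (3S,4S,5E,7S)-8-[(tert-butyldimethylsilyl)oxy]-3-methoxy-5,7-dimethylocta-1,5-dien-4-yl prop-2-enoate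
Product: 9 (5S,6S)-6-[(2E,4S)-5-[(tert-butyldimethylsilyl)oxy]-4-methylpent-2-en-2-yl]-5-methoxy-5,6-dihydro-2H-pyran-2-one
Conditions: second-generation Grubbs catalyst (H2IMes)(PCy3)Cl2Ru=CHPh (5 mol %), CH2Cl2 (0.005 M), 40 °C
Reagents that add atoms: none
Why: Ring-closing metathesis of an acrylate with the monosubstituted alkene gives the 5,6-dihydropyran-2-one; the trisubstituted C8=C9 alkene does not take part, and the six-membered ring fixes C4=C5 as Z.

Step 7
Reactants: 9 (5S,6S)-6-[(2E,4S)-5-[(tert-butyldimethylsilyl)oxy]-4-methylpent-2-en-2-yl]-5-methoxy-5,6-dihydro-2H-pyran-2-one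
Product: 10 (2RS,5S,6S)-6-[(2E,4S)-5-[(tert-butyldimethylsilyl)oxy]-4-methylpent-2-en-2-yl]-5-methoxy-5,6-dihydro-2H-pyran-2-ol
Conditions: i-Bu2AlH (1.1 equiv), CH2Cl2, −78 °C; aq. potassium sodium tartrate
Reagents that add atoms: none
Why: 1,2-Reduction of the unsaturated lactone stops at the lactol at −78 °C; the lactol stores the Z-enal and the free O7 in one ring.

Step 8
Reactants: 10 (2RS,5S,6S)-6-[(2E,4S)-5-[(tert-butyldimethylsilyl)oxy]-4-methylpent-2-en-2-yl]-5-methoxy-5,6-dihydro-2H-pyran-2-ol; 11 ethyl 2-(triphenyl-λ5-phosphanylidene)propanoate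
Product: 13 ethyl (2E,4Z,6S,7S,8E,10S)-11-[(tert-butyldimethylsilyl)oxy]-7-hydroxy-6-methoxy-2,8,10-trimethylundeca-2,4,8-trienoate, via open-chain Z-hydroxy enal 12 (not isolated)
Conditions: 11 (1.5 equiv), PhCO2H (cat.), toluene, 60 °C
Reagents that add atoms: none
Why: Wittig olefination of a lactol through its ring-opened hydroxy aldehyde; the α-methyl ester ylide gives E-C2=C3, the Z-C4=C5 bond is carried over from the ring, and O7 is set free without a protecting group.

Step 9
Reactants: 13 ethyl (2E,4Z,6S,7S,8E,10S)-11-[(tert-butyldimethylsilyl)oxy]-7-hydroxy-6-methoxy-2,8,10-trimethylundeca-2,4,8-trienoate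
Product: 15 ethyl (2E,4Z,6S,7S,8E,10S)-11-[(tert-butyldimethylsilyl)oxy]-7-(carbamoyloxy)-6-methoxy-2,8,10-trimethylundeca-2,4,8-trienoate, via N-trichloroacetyl carbamate 14 (not isolated)
Conditions: Cl3CC(O)NCO, CH2Cl2, 0 °C; then neutral Al2O3
Reagents that add atoms: trichloroacetyl isocyanate, O=C=NC(=O)C(Cl)(Cl)Cl
Why: Carbamoylation of an alcohol with trichloroacetyl isocyanate, then cleavage of the trichloroacetyl group on alumina; the conditions are neutral, so the ester and the Z-alkene are untouched, and O7 is the only free hydroxyl.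

Step 10
Reactants: 15 ethyl (2E,4Z,6S,7S,8E,10S)-11-[(tert-butyldimethylsilyl)oxy]-7-(carbamoyloxy)-6-methoxy-2,8,10-trimethylundeca-2,4,8-trienoate
Product: 16 (2E,4Z,6S,7S,8E,10S)-11-[(tert-butyldimethylsilyl)oxy]-7-(carbamoyloxy)-6-methoxy-2,8,10-trimethylundeca-2,4,8-trienoic acid
Conditions: LiOH·H2O (3 equiv), THF/MeOH/H2O 3:1:1, rt; then 1 M HCl to pH 4, 0 °C
Reagents that add atoms: lithium hydroxide, [Li+].[OH-]
Why: Saponification of the ethyl ester; hydroxide attacks a primary carbamate much more slowly than an ester, and elimination is blocked because the leaving group would be a secondary alkoxide.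

Step 11
Reactants: 17 2,5-dihydroxybenzaldehyde
Product: 18 2-hydroxy-5-[(triisopropylsilyl)oxy]benzaldehyde
Conditions: TIPSCl (1.05 equiv), imidazole, CH2Cl2/DMF, 0 °C
Reagents that add atoms: triisopropylsilyl chloride, CC(C)[Si](Cl)(C(C)C)C(C)C
Why: Selective silylation of the C5 hydroxyl (later O18); the C2 hydroxyl is hydrogen-bonded to the aldehyde and stays free.

Step 12
Reactants: 18 2-hydroxy-5-[(triisopropylsilyl)oxy]benzaldehyde
Product: 19 2-hydroxy-3-nitro-5-[(triisopropylsilyl)oxy]benzaldehyde
Conditions: HNO3 (70 %, 1.1 equiv), AcOH, 10 °C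
Reagents that add atoms: nitric acid, O[N+](=O)[O-]
Why: Electrophilic aromatic nitration; the free phenol directs ortho and the aldehyde meta, both to C3 (later C20), as in the nitration of 5-alkoxysalicylaldehydes.

Step 13
Reactants: 19 2-hydroxy-3-nitro-5-[(triisopropylsilyl)oxy]benzaldehyde
Product: 20 2-(benzyloxy)-3-nitro-5-[(triisopropylsilyl)oxy]benzaldehyde
Conditions: BnBr, K2CO3, acetone, 55 °C
Reagents that add atoms: benzyl bromide, BrCc1ccccc1
Why: Williamson benzylation of the acidic nitrophenol; benzyl is robust beside the nitro group and the coming C15 alkoxide, and is later removed in the same hydrogenation that reduces the nitro group.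

Step 14
Reactants: 20 2-(benzyloxy)-3-nitro-5-[(triisopropylsilyl)oxy]benzaldehyde
Product: 22 (1R,2S)-1-{2-(benzyloxy)-3-nitro-5-[(triisopropylsilyl)oxy]phenyl}-2-methylbut-3-en-1-ol, via diisopinocampheylborinate ester 21 (not isolated)
Conditions: cis-2-butene, n-BuLi, KOt-Bu, THF, −78 to −45 °C; (+)-Ipc2BOMe, −78 °C; BF3·OEt2; 20, −78 °C; then NaBO3·4H2O, THF/H2O, rt
Reagents that add atoms: cis-2-butene, C/C=C\C
Why: Brown (Z)-crotylboration; the chair transition state gives the syn product and the reagent from (−)-α-pinene attacks the Re face of the aryl aldehyde, which sets 15R and 14S; the nitro group, the benzyl ether and the aryl silyl ether are inert to the neutral allylborane.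

Step 15
Reactants: 22 (1R,2S)-1-{2-(benzyloxy)-3-nitro-5-[(triisopropylsilyl)oxy]phenyl}-2-methylbut-3-en-1-ol
Product: 23 {4-(benzyloxy)-3-[(1R,2S)-1-methoxy-2-methylbut-3-en-1-yl]-5-nitrophenoxy}triisopropylsilane
Conditions: Me3OBF4, 1,8-bis(dimethylamino)naphthalene, 4 Å MS, CH2Cl2, rt
Reagents that add atoms: trimethyloxonium tetrafluoroborate, C[O+](C)C.F[B-](F)(F)F
Why: O-methylation of a hindered secondary alcohol with Meerwein's salt and a non-nucleophilic base; no alkoxide is formed, so the nitroarene and the silyl ether are safe.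

Step 16
Reactants: 23 {4-(benzyloxy)-3-[(1R,2S)-1-methoxy-2-methylbut-3-en-1-yl]-5-nitrophenoxy}triisopropylsilane
Product: 25 (3S,4R)-4-{2-(benzyloxy)-3-nitro-5-[(triisopropylsilyl)oxy]phenyl}-4-methoxy-3-methylbutan-1-ol, via B-alkyl-9-borabicyclononane 24 (not isolated)
Conditions: 9-BBN, THF, 0 °C to rt; then NaBO3·4H2O, H2O, rt
Reagents that add atoms: sodium perborate (source of the hydroxyl oxygen), [Na+].[Na+].O[B-]1(O)OO[B-](O)(O)OO1
Why: Anti-Markovnikov hydroboration of the terminal alkene with a bulky borane, then mild perborate oxidation, gives the C12 primary alcohol; 9-BBN does not reduce the nitro group at room temperature.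

Step 17
Reactants: 25 (3S,4R)-4-{2-(benzyloxy)-3-nitro-5-[(triisopropylsilyl)oxy]phenyl}-4-methoxy-3-methylbutan-1-ol
Product: 26 (3S,4R)-4-{3-amino-2-hydroxy-5-[(triisopropylsilyl)oxy]phenyl}-4-methoxy-3-methylbutan-1-ol
Conditions: H2 (1 atm), Pd/C (10 %), EtOAc, rt
Reagents that add atoms: none
Why: Catalytic hydrogenation reduces the nitro group and hydrogenolyses the aryl benzyl ether in one operation; the secondary benzylic methyl ether at C15 is cleaved far more slowly under neutral conditions, and 26 is used at once because aminophenols are air-sensitive.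

Step 18
Reactants: 26 (3S,4R)-4-{3-amino-2-hydroxy-5-[(triisopropylsilyl)oxy]phenyl}-4-methoxy-3-methylbutan-1-ol
Product: 27 2-[(tert-butyldimethylsilyl)oxy]-3-[(1R,2S)-4-[(tert-butyldimethylsilyl)oxy]-1-methoxy-2-methylbutyl]-5-[(triisopropylsilyl)oxy]aniline
Conditions: TBSCl (2.5 equiv), imidazole, DMF, rt
Reagents that add atoms: tert-butyldimethylsilyl chloride, CC(C)(C)[Si](C)(C)Cl
Why: Silylation of the phenol O21 and the primary O12 in one step; oxygen is silylated in preference to the aniline nitrogen, and any N–Si bond is hydrolysed in the work-up.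

Step 19
Reactants: 16 (2E,4Z,6S,7S,8E,10S)-11-[(tert-butyldimethylsilyl)oxy]-7-(carbamoyloxy)-6-methoxy-2,8,10-trimethylundeca-2,4,8-trienoic acid; 27 2-[(tert-butyldimethylsilyl)oxy]-3-[(1R,2S)-4-[(tert-butyldimethylsilyl)oxy]-1-methoxy-2-methylbutyl]-5-[(triisopropylsilyl)oxy]aniline
Product: 28 (2E,4Z,6S,7S,8E,10S)-N-{2-[(tert-butyldimethylsilyl)oxy]-3-[(1R,2S)-4-[(tert-butyldimethylsilyl)oxy]-1-methoxy-2-methylbutyl]-5-[(triisopropylsilyl)oxy]phenyl}-11-[(tert-butyldimethylsilyl)oxy]-7-(carbamoyloxy)-6-methoxy-2,8,10-trimethylundeca-2,4,8-trienamide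
Conditions: BOP-Cl, i-Pr2NEt, toluene, 70 °C
Reagents that add atoms: none
Why: Amide formation through the mixed phosphinic anhydride, the activation used for anilides of α-methyl dienoic acids in this ansamycin class; the carbamate nitrogen is far less nucleophilic than the aniline.

Step 20
Reactants: 28 the seco amide of step 19
Product: 29 (2E,4Z,6S,7S,8E,10S)-N-{2-[(tert-butyldimethylsilyl)oxy]-3-[(1R,2S)-4-hydroxy-1-methoxy-2-methylbutyl]-5-[(triisopropylsilyl)oxy]phenyl}-7-(carbamoyloxy)-11-hydroxy-6-methoxy-2,8,10-trimethylundeca-2,4,8-trienamide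
Conditions: CSA (0.2 equiv), MeOH/CH2Cl2 1:1, 0 °C
Reagents that add atoms: none
Why: Acid-catalysed methanolysis cleaves primary alkyl TBS ethers well before aryl silyl ethers, whose oxygen is less basic; fluoride or base would show the reverse order.

Step 21
Reactants: 29 the seco diol of step 20
Product: 30 (2E,4Z,6S,7S,8E,10S)-N-{2-[(tert-butyldimethylsilyl)oxy]-3-[(1R,2S)-1-methoxy-2-methyl-4-oxobutyl]-5-[(triisopropylsilyl)oxy]phenyl}-7-(carbamoyloxy)-6-methoxy-2,8,10-trimethyl-11-oxoundeca-2,4,8-trienamide
Conditions: Dess–Martin periodinane (3 equiv), NaHCO3, CH2Cl2, 0 °C; filtered cold and used at once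
Reagents that add atoms: none
Why: Dess–Martin oxidation of both primary alcohols under buffered, non-basic conditions; C10, which is α to the new aldehyde and allylic, should keep its configuration if 30 is not stored or chromatographed.

Step 22
Reactants: 30 the seco-dialdehyde of step 21
Product: 31 macrocyclic 11,12-diol (2E,4Z,6S,7S,8E,10S,11R,12S,14S,15R), the target with O18 as triisopropylsilyl ether and O21 as tert-butyldimethylsilyl ether
Conditions: SmI2 (0.1 M in THF, 5 equiv), THF, 30 added over 8 h to a final 0.001 M, −20 °C to rt, no HMPA, no proton donor; then aq. potassium sodium tartrate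
Reagents that add atoms: none
Why: Proposed new method: divalent samarium transfers one electron to an aldehyde of 30, the samarium-bound ketyl adds to the second aldehyde held on the same trivalent samarium (or couples with a second ketyl), and a second electron and protonation on work-up give the diol, so the C11–C12 bond forms by an intramolecular radical coupling under high dilution and slow addition. The closest known reactions are the SmI2 pinacol cyclisation of 1,5- and 1,6-dialdehydes to cis-cycloalkanediols and the low-valent titanium pinacol closure of 14- to 16-membered carbocycles; a stereocontrolled closure of a 19-membered lactam in this way is not known. The one ring formed is the 19-membered macrolactam, closed end to end between the chain termini, with the dienamide, the arene and the E-C8=C9 alkene as rigid segments that reduce the number of rotors to be frozen. C11 is controlled by C10: with the alkenyl group anti to the forming bond (Felkin–Anh), attack on the C11 carbonyl gives the 10,11-syn relation, which is 11R. C12 follows from C11 through the diolate: the erythro isomer needs both oxygens on one samarium with C10 and C13 cis on that five-membered chelate, which the ring can adopt but does not enforce, and HMPA and proton donors are left out to keep the bridge. The step needs chemoselectivity (aldehydes are reduced far faster than the dienamide, the carbamate or the aryl silyl ethers), an intact C10 (non-basic medium, fresh 30) and cyclisation over oligomerisation (final concentration about 0.001 M).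

Step 23
Reactants: 31 the macrocyclic bis-silyl ether of step 22
Product: 32 the target, (2E,4Z,6S,7S,8E,10S,11R,12S,14S,15R)-7-O-carbamoyl-11,12,18,21-tetrahydroxy-6,15-dimethoxy-2,8,10,14-tetramethyl 19-membered ansa lactam (CNP0523404.1)
Conditions: TBAF, AcOH (1:1), THF, 0 °C, argon; degassed work-up with aq. Na2S2O4
Reagents that add atoms: none
Why: Fluoride cleaves aryl silyl ethers within minutes; acetic acid keeps the medium near neutral so the carbamate and the dienamide are safe, and dithionite in the work-up keeps the hydroquinone reduced.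

## Compound list

1 | methyl (2R)-3-hydroxy-2-methylpropanoate | COC(=O)[C@H](C)CO | starting material
2 | methyl (2R)-3-[(tert-butyldimethylsilyl)oxy]-2-methylpropanoate | COC(=O)[C@H](C)CO[Si](C)(C)C(C)(C)C | intermediate
3 | (2R)-3-[(tert-butyldimethylsilyl)oxy]-2-methylpropanal | O=C[C@H](C)CO[Si](C)(C)C(C)(C)C | intermediate
4 | 2-(triphenyl-λ5-phosphanylidene)propanal | CC(C=O)=P(c1ccccc1)(c1ccccc1)c1ccccc1 | starting material
5 | (2E,4S)-5-[(tert-butyldimethylsilyl)oxy]-2,4-dimethylpent-2-enal | O=C/C(C)=C/[C@H](C)CO[Si](C)(C)C(C)(C)C | intermediate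
6 | diisopinocampheylborinate ester of 7 | C=C[C@H](OC)[C@@H](OB([C@H]1C[C@H]2C[C@@H]([C@@H]1C)C2(C)C)[C@H]1C[C@H]2C[C@@H]([C@@H]1C)C2(C)C)/C(C)=C/[C@H](C)CO[Si](C)(C)C(C)(C)C | intermediate (not isolated)
7 | (3S,4S,5E,7S)-8-[(tert-butyldimethylsilyl)oxy]-3-methoxy-5,7-dimethylocta-1,5-dien-4-ol | C=C[C@H](OC)[C@@H](O)/C(C)=C/[C@H](C)CO[Si](C)(C)C(C)(C)C | intermediate
8 | (3S,4S,5E,7S)-8-[(tert-butyldimethylsilyl)oxy]-3-methoxy-5,7-dimethylocta-1,5-dien-4-yl prop-2-enoate | C=C[C@H](OC)[C@@H](OC(=O)C=C)/C(C)=C/[C@H](C)CO[Si](C)(C)C(C)(C)C | intermediate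
9 | (5S,6S)-6-[(2E,4S)-5-[(tert-butyldimethylsilyl)oxy]-4-methylpent-2-en-2-yl]-5-methoxy-5,6-dihydro-2H-pyran-2-one | O=C1C=C[C@H](OC)[C@H](/C(C)=C/[C@H](C)CO[Si](C)(C)C(C)(C)C)O1 | intermediate
10 | (2RS,5S,6S)-6-[(2E,4S)-5-[(tert-butyldimethylsilyl)oxy]-4-methylpent-2-en-2-yl]-5-methoxy-5,6-dihydro-2H-pyran-2-ol (both anomers) | OC1C=C[C@H](OC)[C@H](/C(C)=C/[C@H](C)CO[Si](C)(C)C(C)(C)C)O1 | intermediate
11 | ethyl 2-(triphenyl-λ5-phosphanylidene)propanoate | CCOC(=O)C(C)=P(c1ccccc1)(c1ccccc1)c1ccccc1 | starting material
12 | (2Z,4S,5S,6E,8S)-9-[(tert-butyldimethylsilyl)oxy]-5-hydroxy-4-methoxy-6,8-dimethylnona-2,6-dienal | O=C/C=C\[C@H](OC)[C@@H](O)/C(C)=C/[C@H](C)CO[Si](C)(C)C(C)(C)C | intermediate (not isolated)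
13 | ethyl (2E,4Z,6S,7S,8E,10S)-11-[(tert-butyldimethylsilyl)oxy]-7-hydroxy-6-methoxy-2,8,10-trimethylundeca-2,4,8-trienoate | CCOC(=O)/C(C)=C/C=C\[C@H](OC)[C@@H](O)/C(C)=C/[C@H](C)CO[Si](C)(C)C(C)(C)C | intermediate
14 | ethyl (2E,4Z,6S,7S,8E,10S)-11-[(tert-butyldimethylsilyl)oxy]-6-methoxy-2,8,10-trimethyl-7-{[(trichloroacetyl)carbamoyl]oxy}undeca-2,4,8-trienoate | CCOC(=O)/C(C)=C/C=C\[C@H](OC)[C@@H](OC(=O)NC(=O)C(Cl)(Cl)Cl)/C(C)=C/[C@H](C)CO[Si](C)(C)C(C)(C)C | intermediate (not isolated)
15 | ethyl (2E,4Z,6S,7S,8E,10S)-11-[(tert-butyldimethylsilyl)oxy]-7-(carbamoyloxy)-6-methoxy-2,8,10-trimethylundeca-2,4,8-trienoate | CCOC(=O)/C(C)=C/C=C\[C@H](OC)[C@@H](OC(N)=O)/C(C)=C/[C@H](C)CO[Si](C)(C)C(C)(C)C | intermediate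
16 | (2E,4Z,6S,7S,8E,10S)-11-[(tert-butyldimethylsilyl)oxy]-7-(carbamoyloxy)-6-methoxy-2,8,10-trimethylundeca-2,4,8-trienoic acid | OC(=O)/C(C)=C/C=C\[C@H](OC)[C@@H](OC(N)=O)/C(C)=C/[C@H](C)CO[Si](C)(C)C(C)(C)C | intermediate
17 | 2,5-dihydroxybenzaldehyde | O=Cc1cc(O)ccc1O | starting material
18 | 2-hydroxy-5-[(triisopropylsilyl)oxy]benzaldehyde | O=Cc1cc(O[Si](C(C)C)(C(C)C)C(C)C)ccc1O | intermediate
19 | 2-hydroxy-3-nitro-5-[(triisopropylsilyl)oxy]benzaldehyde | O=Cc1cc(O[Si](C(C)C)(C(C)C)C(C)C)cc([N+](=O)[O-])c1O | intermediate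
20 | 2-(benzyloxy)-3-nitro-5-[(triisopropylsilyl)oxy]benzaldehyde | O=Cc1cc(O[Si](C(C)C)(C(C)C)C(C)C)cc([N+](=O)[O-])c1OCc1ccccc1 | intermediate
21 | diisopinocampheylborinate ester of 22 | C=C[C@H](C)[C@@H](OB([C@H]1C[C@H]2C[C@@H]([C@@H]1C)C2(C)C)[C@H]1C[C@H]2C[C@@H]([C@@H]1C)C2(C)C)c1cc(O[Si](C(C)C)(C(C)C)C(C)C)cc([N+](=O)[O-])c1OCc1ccccc1 | intermediate (not isolated)
22 | (1R,2S)-1-{2-(benzyloxy)-3-nitro-5-[(triisopropylsilyl)oxy]phenyl}-2-methylbut-3-en-1-ol | C=C[C@H](C)[C@@H](O)c1cc(O[Si](C(C)C)(C(C)C)C(C)C)cc([N+](=O)[O-])c1OCc1ccccc1 | intermediate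
23 | {4-(benzyloxy)-3-[(1R,2S)-1-methoxy-2-methylbut-3-en-1-yl]-5-nitrophenoxy}triisopropylsilane | C=C[C@H](C)[C@@H](OC)c1cc(O[Si](C(C)C)(C(C)C)C(C)C)cc([N+](=O)[O-])c1OCc1ccccc1 | intermediate
24 | 9-[(3S,4R)-4-{2-(benzyloxy)-3-nitro-5-[(triisopropylsilyl)oxy]phenyl}-4-methoxy-3-methylbutyl]-9-borabicyclo[3.3.1]nonane | B1(CC[C@H](C)[C@@H](OC)c2cc(O[Si](C(C)C)(C(C)C)C(C)C)cc([N+](=O)[O-])c2OCc2ccccc2)C2CCCC1CCC2 | intermediate (not isolated)
25 | (3S,4R)-4-{2-(benzyloxy)-3-nitro-5-[(triisopropylsilyl)oxy]phenyl}-4-methoxy-3-methylbutan-1-ol | OCC[C@H](C)[C@@H](OC)c1cc(O[Si](C(C)C)(C(C)C)C(C)C)cc([N+](=O)[O-])c1OCc1ccccc1 | intermediate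
26 | (3S,4R)-4-{3-amino-2-hydroxy-5-[(triisopropylsilyl)oxy]phenyl}-4-methoxy-3-methylbutan-1-ol | Nc1cc(O[Si](C(C)C)(C(C)C)C(C)C)cc(c1O)[C@H](OC)[C@@H](C)CCO | intermediate
27 | 2-[(tert-butyldimethylsilyl)oxy]-3-[(1R,2S)-4-[(tert-butyldimethylsilyl)oxy]-1-methoxy-2-methylbutyl]-5-[(triisopropylsilyl)oxy]aniline | Nc1cc(O[Si](C(C)C)(C(C)C)C(C)C)cc(c1O[Si](C)(C)C(C)(C)C)[C@H](OC)[C@@H](C)CCO[Si](C)(C)C(C)(C)C | intermediate
28 | seco amide with TBS ethers on O11, O12 and O21 and a TIPS ether on O18 (name as in step 19) | CC(C)(C)[Si](C)(C)OC[C@@H](C)/C=C(\C)[C@H](OC(N)=O)[C@@H](OC)/C=C\C=C(/C)C(=O)Nc1cc(O[Si](C(C)C)(C(C)C)C(C)C)cc(c1O[Si](C)(C)C(C)(C)C)[C@H](OC)[C@@H](C)CCO[Si](C)(C)C(C)(C)C | intermediate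
29 | seco 11,12-diol (name as in step 20) | OC[C@@H](C)/C=C(\C)[C@H](OC(N)=O)[C@@H](OC)/C=C\C=C(/C)C(=O)Nc1cc(O[Si](C(C)C)(C(C)C)C(C)C)cc(c1O[Si](C)(C)C(C)(C)C)[C@H](OC)[C@@H](C)CCO | intermediate
30 | seco 11,12-dialdehyde (name as in step 21) | O=C[C@@H](C)/C=C(\C)[C@H](OC(N)=O)[C@@H](OC)/C=C\C=C(/C)C(=O)Nc1cc(O[Si](C(C)C)(C(C)C)C(C)C)cc(c1O[Si](C)(C)C(C)(C)C)[C@H](OC)[C@@H](C)CC=O | intermediate
31 | macrocyclic 11,12-diol with O18 triisopropylsilyl and O21 tert-butyldimethylsilyl ethers | CO[C@H]1/C=C\C=C(/C)C(=O)Nc2cc(O[Si](C(C)C)(C(C)C)C(C)C)cc(c2O[Si](C)(C)C(C)(C)C)[C@H](OC)[C@@H](C)C[C@H](O)[C@H](O)[C@@H](C)/C=C(\C)[C@@H]1OC(N)=O | intermediate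
32 | CNP0523404.1 | CO[C@H]1/C=C\C=C(/C)C(=O)Nc2cc(O)cc(c2O)[C@H](OC)[C@@H](C)C[C@H](O)[C@H](O)[C@@H](C)/C=C(\C)[C@@H]1OC(N)=O | target

## Step count and least certain steps

Total step count: 23. Longest linear sequence: 15 steps (steps 1–10 and 19–23, from 1). The arene branch contributes 8 steps (11–18) before the union.

**Step 22 (key step).** The most likely failure is formation of the trans (threo) diol in preference to the cis one. A large ring can place C10 and C13 anti on the samarium diolate, as low-valent titanium closures of large carbocycles do. Simple reduction of the aldehydes without coupling is the second concern. The fallback sets out from 30 and returns to the route at 31. Both aldehydes would be methylenated under non-basic conditions (CH2I2, Zn, Ti(O-i-Pr)4, THF, 0 °C) to give the seco bis-alkene F1. Ring-closing metathesis at high dilution with a Z-selective catalyst, the cyclometalated nitrate carbene Ru(NO3)(=CH-C6H4-2-O-i-Pr)[1-(adamantan-1-yl-2-ide)-3-mesitylimidazolidin-2-ylidene], would give the macrocyclic Z-C11=C12 alkene F2. Dihydroxylation with OsO4 (cat.) and N-methylmorpholine N-oxide adds both oxygens to one face of the Z-alkene and can therefore only give an erythro diol, which is 31 if the C10 centre and the ring direct the reagent to the required face. All three reaction types are known at this ring size. The price is three steps for one, and the face of osmylation and its preference for the isolated cis-alkene over the hindered C8=C9 alkene and the electron-poor diene remain to be established.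

**Step 8.** The most likely failure is isomerisation of the ring-opened Z-enal to the E-enal before olefination, together with conjugate addition of the freed O7 to the new dienoate, because the ylide is slow and the hydroxyl stays free. The fallback sets out from 9 and returns at 13. Lactone 9 would be reduced fully (i-Bu2AlH, excess, 0 °C) to the Z-enediol F3 and silylated on both oxygens (TESCl, imidazole) to give the bis-triethylsilyl ether F4. Swern conditions oxidise a primary triethylsilyl ether directly and would give the O7-protected Z-enal F5. Olefination with 11 at room temperature would give the O7-silylated dienoate F6, and pyridinium p-toluenesulfonate in methanol would remove the secondary triethylsilyl group beside the primary TBS ether to give 13.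

**Step 19.** The most likely failure is slow acylation of the hindered, ortho-silyloxy aniline, which would allow the activated dienoic acid to lose its 4Z geometry. The fallback sets out from 27 and 10 and returns at 28. Aniline 27 would be acylated with 2-bromopropanoyl bromide to give the α-bromo anilide F11. Triphenylphosphine would convert it into the phosphonium bromide F12, and aqueous NaOH would give the anilide-stabilised ylide F13. Wittig reaction of F13 with lactol 10 would form C2=C3 and give the seco amide with free O7, F14. Carbamoylation as in step 9, through the N-trichloroacetyl carbamate F15, would give 28. The amide bond is then made with a small, reactive acyl bromide and no dienoic acid is ever activated.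

**Step 12.** The most likely failure is oxidative loss of the silyl group with quinone formation, because nitric acid is also an oxidant and the substrate is a mono-silylated hydroquinone. The fallback sets out from 17 and returns at 20. The C5 hydroxyl of 17 would be acetylated selectively (Ac2O, pyridine) to give 3-formyl-4-hydroxyphenyl acetate F7, whose electron-poor ester oxygen resists oxidation. Nitration would give the 5-nitro compound F8 and benzylation the benzyl ether F9. Methanolysis of the acetate (K2CO3, MeOH) would give phenol F10, and silylation with TIPSCl and imidazole would give 20.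

## Further compounds

F1 | step 22 | seco bis-alkene, 30 with both aldehydes methylenated (vinyl on C10, allyl on C14) | C=C[C@@H](C)/C=C(\C)[C@H](OC(N)=O)[C@@H](OC)/C=C\C=C(/C)C(=O)Nc1cc(O[Si](C(C)C)(C(C)C)C(C)C)cc(c1O[Si](C)(C)C(C)(C)C)[C@H](OC)[C@@H](C)CC=C
F2 | step 22 | macrolactam with a Z-C11=C12 alkene in place of the diol, O18 TIPS and O21 TBS ethers | CO[C@H]1/C=C\C=C(/C)C(=O)Nc2cc(O[Si](C(C)C)(C(C)C)C(C)C)cc(c2O[Si](C)(C)C(C)(C)C)[C@H](OC)[C@@H](C)C/C=C\[C@@H](C)/C=C(\C)[C@@H]1OC(N)=O
F3 | step 8 | (2Z,4S,5S,6E,8S)-9-[(tert-butyldimethylsilyl)oxy]-4-methoxy-6,8-dimethylnona-2,6-diene-1,5-diol | OC/C=C\[C@H](OC)[C@@H](O)/C(C)=C/[C@H](C)CO[Si](C)(C)C(C)(C)C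
F4 | step 8 | 1,5-bis(triethylsilyl) ether of F3 | CC[Si](CC)(CC)OC/C=C\[C@H](OC)[C@@H](O[Si](CC)(CC)CC)/C(C)=C/[C@H](C)CO[Si](C)(C)C(C)(C)C
F5 | step 8 | (2Z,4S,5S,6E,8S)-9-[(tert-butyldimethylsilyl)oxy]-4-methoxy-6,8-dimethyl-5-[(triethylsilyl)oxy]nona-2,6-dienal | O=C/C=C\[C@H](OC)[C@@H](O[Si](CC)(CC)CC)/C(C)=C/[C@H](C)CO[Si](C)(C)C(C)(C)C
F6 | step 8 | ethyl (2E,4Z,6S,7S,8E,10S)-11-[(tert-butyldimethylsilyl)oxy]-6-methoxy-2,8,10-trimethyl-7-[(triethylsilyl)oxy]undeca-2,4,8-trienoate | CCOC(=O)/C(C)=C/C=C\[C@H](OC)[C@@H](O[Si](CC)(CC)CC)/C(C)=C/[C@H](C)CO[Si](C)(C)C(C)(C)C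
F7 | step 12 | 3-formyl-4-hydroxyphenyl acetate | CC(=O)Oc1ccc(O)c(C=O)c1
F8 | step 12 | 3-formyl-4-hydroxy-5-nitrophenyl acetate | CC(=O)Oc1cc(C=O)c(O)c([N+](=O)[O-])c1
F9 | step 12 | 4-(benzyloxy)-3-formyl-5-nitrophenyl acetate | CC(=O)Oc1cc(C=O)c(OCc2ccccc2)c([N+](=O)[O-])c1
F10 | step 12 | 2-(benzyloxy)-5-hydroxy-3-nitrobenzaldehyde | O=Cc1cc(O)cc([N+](=O)[O-])c1OCc1ccccc1
F11 | step 19 | (2RS)-2-bromo-N-aryl-propanamide of aniline 27 | CC(Br)C(=O)Nc1cc(O[Si](C(C)C)(C(C)C)C(C)C)cc(c1O[Si](C)(C)C(C)(C)C)[C@H](OC)[C@@H](C)CCO[Si](C)(C)C(C)(C)C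
F12 | step 19 | triphenylphosphonium bromide from F11 | CC(C(=O)Nc1cc(O[Si](C(C)C)(C(C)C)C(C)C)cc(c1O[Si](C)(C)C(C)(C)C)[C@H](OC)[C@@H](C)CCO[Si](C)(C)C(C)(C)C)[P+](c1ccccc1)(c1ccccc1)c1ccccc1.[Br-]
F13 | step 19 | anilide-stabilised ylide, N-aryl 2-(triphenyl-λ5-phosphanylidene)propanamide of 27 | CC(C(=O)Nc1cc(O[Si](C(C)C)(C(C)C)C(C)C)cc(c1O[Si](C)(C)C(C)(C)C)[C@H](OC)[C@@H](C)CCO[Si](C)(C)C(C)(C)C)=P(c1ccccc1)(c1ccccc1)c1ccccc1
F14 | step 19 | seco amide 28 with a free hydroxyl on C7 in place of the carbamate | CC(C)(C)[Si](C)(C)OC[C@@H](C)/C=C(\C)[C@H](O)[C@@H](OC)/C=C\C=C(/C)C(=O)Nc1cc(O[Si](C(C)C)(C(C)C)C(C)C)cc(c1O[Si](C)(C)C(C)(C)C)[C@H](OC)[C@@H](C)CCO[Si](C)(C)C(C)(C)C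
F15 | step 19 | N-trichloroacetyl carbamate of F14 | CC(C)(C)[Si](C)(C)OC[C@@H](C)/C=C(\C)[C@H](OC(=O)NC(=O)C(Cl)(Cl)Cl)[C@@H](OC)/C=C\C=C(/C)C(=O)Nc1cc(O[Si](C(C)C)(C(C)C)C(C)C)cc(c1O[Si](C)(C)C(C)(C)C)[C@H](OC)[C@@H](C)CCO[Si](C)(C)C(C)(C)C
A1 | alternative 1 | 3-(diallylamino)-4-hydroxy-4-(alk-1-en-2-yl)cyclobut-2-en-1-one carrying the C5–C15 chain | O=C1C=C(N(CC=C)CC=C)C1(O)C(=C)[C@H](OC)[C@@H](C)C[C@H](O[Si](C)(C)C(C)(C)C)[C@H](O[Si](C)(C)C(C)(C)C)[C@@H](C)/C=C(\C)[C@H](O[Si](CC)(CC)CC)[C@@H](OC)C#CC
A2 | alternative 1 | 2-(diallylamino)hydroquinone carrying the C5–C15 chain on C16 | Oc1cc(N(CC=C)CC=C)c(O)c(c1)[C@H](OC)[C@@H](C)C[C@H](O[Si](C)(C)C(C)(C)C)[C@H](O[Si](C)(C)C(C)(C)C)[C@@H](C)/C=C(\C)[C@H](O[Si](CC)(CC)CC)[C@@H](OC)C#CC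
A3 | alternative 2 | seco compound with the anilide-stabilised C2 ylide and the C3 lactol, phenols as methoxymethyl ethers | CC(=P(c1ccccc1)(c1ccccc1)c1ccccc1)C(=O)Nc1cc(OCOC)cc(c1OCOC)[C@H](OC)[C@@H](C)C[C@H](O[Si](C)(C)C(C)(C)C)[C@H](O[Si](C)(C)C(C)(C)C)[C@@H](C)/C=C(\C)[C@@H]1OC(O)C=C[C@@H]1OC
A4 | alternative 2 | macrolactam with free C7 hydroxyl, phenols as methoxymethyl ethers | CO[C@H]1/C=C\C=C(/C)C(=O)Nc2cc(OCOC)cc(c2OCOC)[C@H](OC)[C@@H](C)C[C@H](O[Si](C)(C)C(C)(C)C)[C@H](O[Si](C)(C)C(C)(C)C)[C@@H](C)/C=C(\C)[C@@H]1O
A5 | alternative 3 | seco-diyne with methyl-capped alkynes at C4 and C5 | CC#C/C=C(\C)C(=O)Nc1cc(O[Si](C)(C)C(C)(C)C)cc(c1O[Si](C)(C)C(C)(C)C)[C@H](OC)[C@@H](C)C[C@H](O[Si](C)(C)C(C)(C)C)[C@H](O[Si](C)(C)C(C)(C)C)[C@@H](C)/C=C(\C)[C@H](O[Si](CC)(CC)CC)[C@@H](OC)C#CC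
A6 | alternative 3 | 4,5-didehydro macrolactam (cyclic 2E-en-4-yne) | CO[C@H]1C#C\C=C(/C)C(=O)Nc2cc(O[Si](C)(C)C(C)(C)C)cc(c2O[Si](C)(C)C(C)(C)C)[C@H](OC)[C@@H](C)C[C@H](O[Si](C)(C)C(C)(C)C)[C@H](O[Si](C)(C)C(C)(C)C)[C@@H](C)/C=C(\C)[C@@H]1O[Si](CC)(CC)CC
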